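**Plan**

1. Numbering: C1 is the isobutyryl-bearing cage carbon between the C2 and C9 ketones; C3 is the quaternary ring-fusion carbon, C4 a ketone, C5 the geranyl carbon, C6 a CH2, C7 a CH, C8 a CMe2; C10 (CH2) and C11 (CH) join C7 to C3; C12 (CMe2), C13 (isopropenyl CH) and C14 (CH2) complete the cyclopentane.
2. Retrosynthetic cuts: C1–C2 and C1–C9 (two acylations of the α-carbon of an isopropyl ketone), then C4–C5 and C5–C6 (C5 leaves with its geranyl group and the C9 ester), then C7–C8, C3–C4, C10–C11 and C13–isopropenyl.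
3. Enabling feature: C5 is quaternary, lies between the C4 ketone and the C6 methylene of the seven-membered ring C3–C4–C5–C6–C7–C10–C11, and carries the geranyl chain and the C9 carbonyl. This is the pattern left when an α-geranyl α-diazo ester inserts next to the ketone of the six-membered ring C3–C4–C6–C7–C10–C11.
4. Forward order of rings: cyclopentane (bought as the enone) → six-membered ring by C3–C4 acylation (cis-hydrindanone) → side chain on C7 → seven-membered ring by insertion of C5 → ring C1/C9/C5/C6/C7/C8 by Claisen condensation → cage ring C1/C2/C3/C4/C5/C9 by C-acylation.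
5. Stereochemistry: C13 from a rhodium/(S)-BINAP conjugate addition; C11 by alkylation anti to the isopropenyl group; C3 by the tether (cis fusion); C7 by radical attack on the convex face; C5 by the chiral scandium catalyst; C1 by the cage.

Key step: step 17

Remark: the side-chain ketone is carried unprotected; it is flanked by an isopropyl and a neopentyl carbon and cannot chelate scandium, whereas the C4 ketone is part of a β-keto ester chelate.
Remark: the sense of induction of (S)-BINAP is assigned by analogy, and the enantiomer of the N,N'-dioxide ligand is chosen to deliver 23; in each case both ligand enantiomers would be screened on the first run.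

**Route**

Step 1
Reactants: 1 4,4-dimethylcyclopent-2-en-1-one
Product: 2 (S)-3,3-dimethyl-4-(prop-1-en-2-yl)cyclopentan-1-one
Conditions: [Rh(cod)2]PF6 (3 mol %), (S)-BINAP (3.3 mol %), potassium trifluoro(prop-1-en-2-yl)borate (2 equiv), toluene/H2O 10:1, 100 °C
Reagents that add atoms: potassium trifluoro(prop-1-en-2-yl)borate, C=C(C)[B-](F)(F)F.[K+]
Why: Rhodium/BINAP-catalysed asymmetric 1,4-addition of an alkenyl boron reagent to a cyclic enone; the chiral rhodium alkenyl complex should add to one enantioface of the enone and set C13 as (S).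

Step 2
Reactants: 2 (S)-3,3-dimethyl-4-(prop-1-en-2-yl)cyclopentan-1-one
Product: 3 allyl 4,4-dimethyl-2-oxo-5-(prop-1-en-2-yl)cyclopentane-1-carboxylate
Conditions: NaH (2.5 equiv), diallyl carbonate (2.5 equiv), THF, 65 °C; aq. NH4Cl
Reagents that add atoms: diallyl carbonate, C=CCOC(=O)OCC=C
Why: Claisen-type C-acylation of the ketone under thermodynamic control should take the less hindered α-methylene C14 (next to the tertiary C13) and not the neopentyl C11; the product is held as its sodium enolate, and the ester leaves C11 as the only site for a second deprotonation.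

Step 3
Reactants: 4 4-bromobutanoyl chloride
Product: 5 4-bromo-N-methoxy-N-methylbutanamide
Conditions: MeNH(OMe)·HCl (1.05 equiv), Et3N (2.2 equiv), CH2Cl2, 0 °C
Reagents that add atoms: N,O-dimethylhydroxylamine hydrochloride, CNOC.Cl
Why: Aminolysis of an acid chloride gives the Weinreb amide; the primary bromide is inert at 0 °C.

Step 4
Reactants: 3 allyl 4,4-dimethyl-2-oxo-5-(prop-1-en-2-yl)cyclopentane-1-carboxylate; 5 4-bromo-N-methoxy-N-methylbutanamide
Product: 6 allyl 3-[4-[methoxy(methyl)amino]-4-oxobutyl]-4,4-dimethyl-2-oxo-5-(prop-1-en-2-yl)cyclopentane-1-carboxylate (chain on C11 trans to isopropenyl)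
Conditions: LiN(i-Pr)2 (2.2 equiv), THF, −78 → 0 °C; then 5 (1.2 equiv), DMPU, −78 → 0 °C; aq. NH4Cl
Reagents that add atoms: none
Why: γ-Alkylation of a β-keto ester dianion: the second deprotonation can only occur at C11, the more reactive terminus; the isopropenyl group on C13 pushes the cis methyl of C12 over its own face, so the bromide should enter anti to it and set C11 with the chain trans to isopropenyl.

Step 5
Reactants: 6 allyl 3-[4-[methoxy(methyl)amino]-4-oxobutyl]-4,4-dimethyl-2-oxo-5-(prop-1-en-2-yl)cyclopentane-1-carboxylate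
Product: 8 4-[2,2-dimethyl-5-oxo-3-(prop-1-en-2-yl)cyclopentyl]-N-methoxy-N-methylbutanamide, via β-keto acid 7 (not isolated)
Conditions: Pd(PPh3)4 (5 mol %), morpholine (5 equiv), THF, 25 °C
Reagents that add atoms: none
Why: Palladium-catalysed allyl transfer to morpholine (Tsuji–Trost deallylation) and spontaneous decarboxylation of the β-keto acid remove the C14 ester under neutral conditions that should leave C11 unepimerised.

Step 6
Reactants: 8 4-[2,2-dimethyl-5-oxo-3-(prop-1-en-2-yl)cyclopentyl]-N-methoxy-N-methylbutanamide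
Product: 9 5-[4-[methoxy(methyl)amino]-4-oxobutyl]-4,4-dimethyl-3-(prop-1-en-2-yl)cyclopent-1-en-1-yl trifluoromethanesulfonate
Conditions: KN(SiMe3)2 (1.1 equiv), THF, −78 °C; then PhNTf2 (1.15 equiv), −78 → 0 °C
Reagents that add atoms: N-phenylbis(trifluoromethanesulfonimide), O=S(=O)(N(c1ccccc1)S(=O)(=O)C(F)(F)F)C(F)(F)F
Why: Kinetic enolisation and O-sulfonylation: the hindered base should take a proton from the methylene C14 and not from the substituted, neopentyl C11–H, giving the C3=C14 enol triflate with C11 intact.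

Step 7
Reactants: 9 5-[4-[methoxy(methyl)amino]-4-oxobutyl]-4,4-dimethyl-3-(prop-1-en-2-yl)cyclopent-1-en-1-yl trifluoromethanesulfonate
Product: 10 5-[4-[methoxy(methyl)amino]-4-oxobutyl]-4,4-dimethyl-3-(prop-1-en-2-yl)cyclopent-1-ene-1-carboxylic acid
Conditions: Pd(OAc)2 (5 mol %), PPh3 (10 mol %), CO (1 atm), KOAc (4 equiv), DMF, 25–50 °C; then H2O, dilute HCl
Reagents that add atoms: carbon monoxide, [C-]#[O+]; water, O
Why: Palladium-catalysed hydroxycarbonylation of an enol triflate (oxidative addition, CO insertion, acyl transfer to acetate, hydrolysis) puts the carboxyl carbon C2 on C3.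

Step 8
Reactants: 10 5-[4-[methoxy(methyl)amino]-4-oxobutyl]-4,4-dimethyl-3-(prop-1-en-2-yl)cyclopent-1-ene-1-carboxylic acid
Product: 11 tert-butyl 5-[4-[methoxy(methyl)amino]-4-oxobutyl]-4,4-dimethyl-3-(prop-1-en-2-yl)cyclopent-1-ene-1-carboxylate
Conditions: Boc2O (2 equiv), DMAP (0.3 equiv), t-BuOH/THF, 40 °C
Reagents that add atoms: di-tert-butyl dicarbonate, CC(C)(C)OC(=O)OC(=O)OC(C)(C)C
Why: DMAP-catalysed esterification through the mixed carbonic anhydride gives the tert-butyl ester without acid; this ester keeps C2 inert to bases and enolates until the last step, where it is converted to the acid chloride through its silyl ester, so that no free β-keto acid or carboxylate is formed.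

Step 9
Reactants: 11 tert-butyl 5-[4-[methoxy(methyl)amino]-4-oxobutyl]-4,4-dimethyl-3-(prop-1-en-2-yl)cyclopent-1-ene-1-carboxylate
Product: 12 tert-butyl 2-[4-[methoxy(methyl)amino]-4-oxobutyl]-3,3-dimethyl-4-(prop-1-en-2-yl)cyclopentane-1-carboxylate (mixture of C3 epimers)
Conditions: Cu(OAc)2·H2O (5 mol %), 1,2-bis(diphenylphosphino)benzene (5 mol %), (EtO)2MeSiH (2 equiv), t-BuOH (2 equiv), toluene, 25 °C
Reagents that add atoms: none
Why: Copper hydride-catalysed conjugate reduction takes only the polarised C3=C14 bond (isopropenyl and Weinreb amide are untouched); the configuration of C3 does not matter because C3 is enolised in step 10.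

Step 10
Reactants: 12 tert-butyl 2-[4-[methoxy(methyl)amino]-4-oxobutyl]-3,3-dimethyl-4-(prop-1-en-2-yl)cyclopentane-1-carboxylate
Product: 13 tert-butyl 1,1-dimethyl-4-oxo-2-(prop-1-en-2-yl)octahydro-3aH-indene-3a-carboxylate (cis-fused; ester, H11 and isopropenyl on one face)
Conditions: LiN(SiMe3)2 (1.5 equiv), THF, −78 → 0 °C; aq. NH4Cl
Reagents that add atoms: none
Why: Intramolecular Claisen-type acylation of an ester enolate by a Weinreb amide (Dieckmann-like 6-exo-trig closure): the silylamide enolises the ester at C3 but not the less acidic amide, the chelated tetrahedral adduct blocks retro-Claisen and over-addition, and the three-carbon tether from C11 reaches only one face of C3, so the ring closes cis-fused and C3 is set with the ester cis to H11 and to the isopropenyl group.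

Step 11
Reactants: 13 tert-butyl 1,1-dimethyl-4-oxo-2-(prop-1-en-2-yl)octahydro-3aH-indene-3a-carboxylate
Product: 14 tert-butyl 1,1-dimethyl-4-oxo-2-(prop-1-en-2-yl)-1,2,3,4,7,7a-hexahydro-3aH-indene-3a-carboxylate
Conditions: IBX (2.5 equiv), DMSO, 70 °C
Reagents that add atoms: none
Why: IBX-mediated α,β-dehydrogenation of a ketone; C4 has one enolisable α-carbon (C6, since C3 is quaternary), so the C6=C7 enone forms regiospecifically.

Step 12
Reactants: 15 2,2-dimethylsuccinic anhydride
Product: 16 2,2,5-trimethyl-4-oxohexanoic acid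
Conditions: i-PrMgCl (1.05 equiv), THF, −78 → −30 °C; aq. HCl
Reagents that add atoms: isopropylmagnesium chloride, CC(C)[Mg]Cl
Why: Acylation of a Grignard reagent by a cyclic anhydride should occur at the carbonyl remote from the gem-dimethyl group and stop at the keto carboxylate at low temperature.

Step 13
Reactants: 16 2,2,5-trimethyl-4-oxohexanoic acid
Product: 17 1,3-dioxoisoindolin-2-yl 2,2,5-trimethyl-4-oxohexanoate
Conditions: N-hydroxyphthalimide (1.1 equiv), N,N'-diisopropylcarbodiimide (1.1 equiv), DMAP (10 mol %), CH2Cl2, 25 °C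
Reagents that add atoms: N-hydroxyphthalimide, O=C1N(O)C(=O)c2ccccc12
Why: Carbodiimide (Steglich-type) esterification gives the redox-active ester that serves as precursor of the tertiary radical at C8.

Step 14
Reactants: 14 tert-butyl 1,1-dimethyl-4-oxo-2-(prop-1-en-2-yl)-1,2,3,4,7,7a-hexahydro-3aH-indene-3a-carboxylate; 17 1,3-dioxoisoindolin-2-yl 2,2,5-trimethyl-4-oxohexanoate
Product: 18 tert-butyl 6-(2,5-dimethyl-4-oxohexan-2-yl)-1,1-dimethyl-4-oxo-2-(prop-1-en-2-yl)octahydro-3aH-indene-3a-carboxylate (side chain on C7 cis to the ester)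
Conditions: Ru(bpy)3(PF6)2 (1 mol %), Hantzsch ester (1.5 equiv), i-Pr2NEt·HBF4 (1 equiv), CH2Cl2, blue LEDs, 25 °C
Reagents that add atoms: none
Why: Photoredox decarboxylative Giese addition: one-electron reduction of the N-acyloxyphthalimide releases CO2 and the tertiary C8 radical, which should add to the enone β-carbon C7 on the convex face, anti to C12 on C11 (the trans-3,5 preference of 5-substituted cyclohexenones); this forms the C7–C8 bond and sets C7.

Step 15
Reactants: 19 methyl acetoacetate; 20 geranyl bromide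
Product: 21 methyl (E)-2-acetyl-5,9-dimethyldeca-4,8-dienoate (racemic)
Conditions: NaH (1.0 equiv), 19 (1.5 equiv), THF, 0 °C; then 20, 0 → 25 °C
Reagents that add atoms: none
Why: Acetoacetic ester C-alkylation (SN2 at the primary allylic bromide) keeps the E-alkene; the excess keto ester limits dialkylation.

Step 16
Reactants: 21 methyl (E)-2-acetyl-5,9-dimethyldeca-4,8-dienoate
Product: 22 methyl (E)-2-diazo-5,9-dimethyldeca-4,8-dienoate
Conditions: 4-acetamidobenzenesulfonyl azide (1.3 equiv), DBU (1.5 equiv), MeCN, 0 → 25 °C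
Reagents that add atoms: 4-acetamidobenzenesulfonyl azide, CC(=O)Nc1ccc(cc1)S(=O)(=O)N=[N+]=[N-]
Why: Regitz deacylative diazo transfer: the enolate adds to the sulfonyl azide and the adduct fragments with loss of the acetyl group as the N-acetylsulfonamide.

Step 17
Reactants: 18 tert-butyl 6-(2,5-dimethyl-4-oxohexan-2-yl)-1,1-dimethyl-4-oxo-2-(prop-1-en-2-yl)octahydro-3aH-indene-3a-carboxylate; 22 methyl (E)-2-diazo-5,9-dimethyldeca-4,8-dienoate
Product: 23 3a-tert-butyl 5-methyl 5-[(E)-3,7-dimethylocta-2,6-dien-1-yl]-7-(2,5-dimethyl-4-oxohexan-2-yl)-1,1-dimethyl-4-oxo-2-(prop-1-en-2-yl)octahydroazulene-3a,5(1H)-dicarboxylate (C9 ester on C5 cis to the C2 ester and to the C7 side chain)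
Conditions: Sc(OTf)3 (10 mol %), chiral N,N'-dioxide ligand from D- or L-ramipril acid and 2,6-diisopropylaniline (11 mol %, of the appropriate hand), 4 Å molecular sieves, CH2Cl2, 0 → 30 °C; 22 (2 equiv) added slowly
Reagents that add atoms: none
Why: The trivalent scandium complex binds the β-keto ester of 18 as a chelate, the nucleophilic diazo carbon of 22 adds to the C4 carbonyl, and C6 then shifts from C4 to the diazonium carbon as N2 leaves, which restores the C4 ketone and places C5 between C4 and C6. The closest known reaction is the scandium triflate/N,N'-dioxide-catalysed homologation of cyclic ketones with α-alkyl α-diazo esters to β-keto esters with a quaternary carbon, here applied to a hindered α-quaternary ketone. The seven-membered ring is not closed by cyclisation but by ring enlargement, a 1,2-shift of the C4–C6 ring bond that amounts to a one-carbon insertion. The new stereocentre C5 is set by the chiral ligand, which selects the enantioface of the diazo carbon, together with approach of the reagent to the convex face of the cis-hydrindanone; the ligand enantiomer that places the C9 ester cis to the C2 ester would be used. The step needs migration of C6 and not C3, secured because C3 is quaternary, electron-poor and tied into the chelate, and reaction at C4 and not at the side-chain ketone, secured by chelation and by the isopropyl and neopentyl flanks of the latter. The alkenes are not at risk because no metal carbene is formed.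

Step 18
Reactants: 23 3a-tert-butyl 5-methyl 5-[(E)-3,7-dimethylocta-2,6-dien-1-yl]-7-(2,5-dimethyl-4-oxohexan-2-yl)-1,1-dimethyl-4-oxo-2-(prop-1-en-2-yl)octahydroazulene-3a,5(1H)-dicarboxylate
Product: 24 bicyclic 2-isobutyryl-1,3-dione tert-butyl ester (C1–C9 bond closed; drawn as the C9 enol)
Conditions: LiN(SiMe3)2 (2.3 equiv), THF, −78 → 0 °C; aq. NH4Cl
Reagents that add atoms: none
Why: Intramolecular Claisen condensation (6-exo-trig): the enolate at C1 of the side-chain ketone attacks the C9 methyl ester, which sits 1,3-cis to the side chain on the seven-membered ring, and the product is protected as its lithium enolate; the tert-butyl ester is too hindered to react and the C4 ketone has no α-hydrogen.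

Step 19
Reactants: 24 bicyclic 2-isobutyryl-1,3-dione tert-butyl ester
Product: 27 CNP0280463.1 (target cage tetraketone), via bis-silyl derivative 25 (not isolated), via acid chloride 26 (not isolated)
Conditions: TMSOTf (3 equiv), 2,6-lutidine (4 equiv), CH2Cl2, 0 → 25 °C; volatiles removed; (COCl)2 (1.5 equiv), DMF (cat.), CH2Cl2, 0 °C; then ZnCl2 (1 equiv), CH2Cl2/Et2O, 0 → 25 °C
Reagents that add atoms: none
Why: Proposed new method: the silyl triflate converts the tert-butyl ester into the silyl ester (loss of isobutene) and the enol into its silyl ether, oxalyl chloride turns the silyl ester into the acid chloride without a free β-keto acid, and zinc chloride should then promote attack of the silyl enol ether carbon C1 on the C2 acid chloride through a six-membered transition state with loss of Me3SiCl, the chloride leaving group making the acylation irreversible although the product cannot enolise; the closest known reactions are the zinc chloride-mediated C-acylation of silyl enol ethers of ketones and 1,3-diketones with acid chlorides and the Effenberger-type cyclisation to bicyclo[3.3.1]nonane-2,4,9-triones; C1, the last stereocentre, is fixed by the cage.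

**Compound list**

1 | 4,4-dimethylcyclopent-2-en-1-one | CC1(C)CC(=O)C=C1 | starting material
2 | (S)-3,3-dimethyl-4-(prop-1-en-2-yl)cyclopentan-1-one | C=C(C)[C@@H]1CC(=O)CC1(C)C | intermediate
3 | allyl 4,4-dimethyl-2-oxo-5-(prop-1-en-2-yl)cyclopentane-1-carboxylate (C13 as in 2; labile C14 centre drawn with the ester trans to isopropenyl) | C=C(C)[C@@H]1[C@@H](C(=O)OCC=C)C(=O)CC1(C)C | intermediate
4 | 4-bromobutanoyl chloride | O=C(Cl)CCCBr | starting material
5 | 4-bromo-N-methoxy-N-methylbutanamide | CON(C)C(=O)CCCBr | intermediate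
6 | allyl 3-[4-[methoxy(methyl)amino]-4-oxobutyl]-4,4-dimethyl-2-oxo-5-(prop-1-en-2-yl)cyclopentane-1-carboxylate (chain on C11 trans to isopropenyl; C14 labile) | C=C(C)[C@@H]1[C@@H](C(=O)OCC=C)C(=O)[C@@H](CCCC(=O)N(C)OC)C1(C)C | intermediate
7 | 3-[4-[methoxy(methyl)amino]-4-oxobutyl]-4,4-dimethyl-2-oxo-5-(prop-1-en-2-yl)cyclopentane-1-carboxylic acid | C=C(C)[C@@H]1[C@@H](C(=O)O)C(=O)[C@@H](CCCC(=O)N(C)OC)C1(C)C | intermediate
8 | 4-[2,2-dimethyl-5-oxo-3-(prop-1-en-2-yl)cyclopentyl]-N-methoxy-N-methylbutanamide (chain trans to isopropenyl) | C=C(C)[C@@H]1CC(=O)[C@@H](CCCC(=O)N(C)OC)C1(C)C | intermediate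
9 | 5-[4-[methoxy(methyl)amino]-4-oxobutyl]-4,4-dimethyl-3-(prop-1-en-2-yl)cyclopent-1-en-1-yl trifluoromethanesulfonate | C=C(C)[C@@H]1C=C(OS(=O)(=O)C(F)(F)F)[C@@H](CCCC(=O)N(C)OC)C1(C)C | intermediate
10 | 5-[4-[methoxy(methyl)amino]-4-oxobutyl]-4,4-dimethyl-3-(prop-1-en-2-yl)cyclopent-1-ene-1-carboxylic acid | C=C(C)[C@@H]1C=C(C(=O)O)[C@@H](CCCC(=O)N(C)OC)C1(C)C | intermediate
11 | tert-butyl 5-[4-[methoxy(methyl)amino]-4-oxobutyl]-4,4-dimethyl-3-(prop-1-en-2-yl)cyclopent-1-ene-1-carboxylate | C=C(C)[C@@H]1C=C(C(=O)OC(C)(C)C)[C@@H](CCCC(=O)N(C)OC)C1(C)C | intermediate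
12 | tert-butyl 2-[4-[methoxy(methyl)amino]-4-oxobutyl]-3,3-dimethyl-4-(prop-1-en-2-yl)cyclopentane-1-carboxylate (both C3 epimers; that centre left undefined) | C=C(C)[C@@H]1CC(C(=O)OC(C)(C)C)[C@@H](CCCC(=O)N(C)OC)C1(C)C | intermediate
13 | tert-butyl 1,1-dimethyl-4-oxo-2-(prop-1-en-2-yl)octahydro-3aH-indene-3a-carboxylate (cis-fused; ester, H11 and isopropenyl on one face) | C=C(C)[C@@H]1C[C@@]2(C(=O)OC(C)(C)C)C(=O)CCC[C@H]2C1(C)C | intermediate
14 | tert-butyl 1,1-dimethyl-4-oxo-2-(prop-1-en-2-yl)-1,2,3,4,7,7a-hexahydro-3aH-indene-3a-carboxylate | C=C(C)[C@@H]1C[C@@]2(C(=O)OC(C)(C)C)C(=O)C=CC[C@H]2C1(C)C | intermediate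
15 | 2,2-dimethylsuccinic anhydride | CC1(C)CC(=O)OC1=O | starting material
16 | 2,2,5-trimethyl-4-oxohexanoic acid | CC(C)C(=O)CC(C)(C)C(=O)O | intermediate
17 | 1,3-dioxoisoindolin-2-yl 2,2,5-trimethyl-4-oxohexanoate | CC(C)C(=O)CC(C)(C)C(=O)ON1C(=O)c2ccccc2C1=O | intermediate
18 | tert-butyl 6-(2,5-dimethyl-4-oxohexan-2-yl)-1,1-dimethyl-4-oxo-2-(prop-1-en-2-yl)octahydro-3aH-indene-3a-carboxylate (cis-fused; side chain on C7 cis to the ester) | C=C(C)[C@@H]1C[C@@]2(C(=O)OC(C)(C)C)C(=O)C[C@@H](C[C@H]2C1(C)C)C(C)(C)CC(=O)C(C)C | intermediate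
19 | methyl acetoacetate | COC(=O)CC(C)=O | starting material
20 | geranyl bromide | CC(C)=CCC/C(C)=C/CBr | starting material
21 | methyl (E)-2-acetyl-5,9-dimethyldeca-4,8-dienoate (racemic) | COC(=O)C(C(C)=O)C/C=C(\C)CCC=C(C)C | intermediate
22 | methyl (E)-2-diazo-5,9-dimethyldeca-4,8-dienoate | COC(=O)C(=[N+]=[N-])C/C=C(\C)CCC=C(C)C | intermediate
23 | 3a-tert-butyl 5-methyl 5-[(E)-3,7-dimethylocta-2,6-dien-1-yl]-7-(2,5-dimethyl-4-oxohexan-2-yl)-1,1-dimethyl-4-oxo-2-(prop-1-en-2-yl)octahydroazulene-3a,5(1H)-dicarboxylate (C2 ester, C9 ester and C7 side chain on one face) | C=C(C)[C@@H]1C[C@@]2(C(=O)OC(C)(C)C)C(=O)[C@@](C(=O)OC)(C/C=C(\C)CCC=C(C)C)C[C@@H](C[C@H]2C1(C)C)C(C)(C)CC(=O)C(C)C | intermediate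
24 | bicyclic 2-isobutyryl-1,3-dione tert-butyl ester (C1–C9 closed; C9 enol) | C=C(C)[C@@H]1C[C@@]2(C(=O)OC(C)(C)C)C(=O)[C@@]3(C/C=C(\C)CCC=C(C)C)C[C@@H](C[C@H]2C1(C)C)C(C)(C)C(C(=O)C(C)C)=C3O | intermediate
25 | trimethylsilyl ester and trimethylsilyl enol ether of 24 | C=C(C)[C@@H]1C[C@@]2(C(=O)O[Si](C)(C)C)C(=O)[C@@]3(C/C=C(\C)CCC=C(C)C)C[C@@H](C[C@H]2C1(C)C)C(C)(C)C(C(=O)C(C)C)=C3O[Si](C)(C)C | intermediate
26 | C2 acid chloride bearing the C9 trimethylsilyl enol ether | C=C(C)[C@@H]1C[C@@]2(C(Cl)=O)C(=O)[C@@]3(C/C=C(\C)CCC=C(C)C)C[C@@H](C[C@H]2C1(C)C)C(C)(C)C(C(=O)C(C)C)=C3O[Si](C)(C)C | intermediate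
27 | CNP0280463.1 | C=C(C)[C@@H]1C[C@@]23C(=O)[C@@]4(C/C=C(\C)CCC=C(C)C)C[C@@H](C[C@H]2C1(C)C)C(C)(C)[C@](C(=O)C(C)C)(C4=O)C3=O | target

**Step count**

Total: 19 steps. Longest linear sequence: 14 steps (1, 2, 4, 5, 6, 7, 8, 9, 10, 11, 14, 17, 18, 19).

**Steps most likely to fail**

Step 19. The enol oxygen may be acylated faster than C1, or the tertiary acid chloride may ionise before the C–C bond forms. The fallback sets out from the acid chloride 26 and uses an aldol closure in place of the acylation. Ethanethiol and Et3N in CH2Cl2 would give the S-ethyl thioester F1, the silyl enol ether being cleaved on aqueous work-up. Fukuyama reduction (Et3SiH, Pd/C, acetone) would give the aldehyde F2. Intramolecular aldol addition of the 1,3-diketone carbon C1 to the aldehyde (DBU, CH2Cl2) would close the cage as the C2 carbinol F3. Dess–Martin oxidation of the carbinol rejoins the route at 27.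

Step 17. The tetrasubstituted diazo carbon may add too slowly to the hindered C4 carbonyl, so that 1,2-hydride shift of the diazo ester wins, or facial control at C5 may be poor. The fallback sets out from 18 and separates the insertion from the geranylation. Methyl diazoacetate with Sc(OTf)3 (10 mol %) in CH2Cl2 should insert an unsubstituted carbon by the same C6 shift and give the ring-expanded β-keto diester F4 with hydrogen on C5. C-Alkylation of F4 with geranyl bromide 20 (K2CO3, acetone), expected to occur anti to the C7 side chain, rejoins the route at 23.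

Step 14. The tertiary radical may be reduced before it adds to the enone, or it may add to the concave face. The fallback sets out from 14 and uses an ionic conjugate addition followed by chain extension. Hosomi–Sakurai addition of prenyltrimethylsilane (TiCl4, CH2Cl2, −78 °C) would give the C7 1,1-dimethylallyl ketone F5. Rhodium-catalysed hydroboration of the monosubstituted alkene (catecholborane, RhCl(PPh3)3, then NaOH/H2O2) would give the primary alcohol F6. Dess–Martin oxidation would give the aldehyde F7, addition of i-PrMgCl at −78 °C the secondary alcohol F8, and a second Dess–Martin oxidation rejoins the route at 18.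

**Further compounds**

F1 | step 19 | S-ethyl thioester at C2 of the bicyclic 2-isobutyryl-1,3-dione (C9 enol) | C=C(C)[C@@H]1C[C@@]2(C(=O)SCC)C(=O)[C@@]3(C/C=C(\C)CCC=C(C)C)C[C@@H](C[C@H]2C1(C)C)C(C)(C)C(C(=O)C(C)C)=C3O
F2 | step 19 | C2 aldehyde of the bicyclic 2-isobutyryl-1,3-dione (C9 enol) | C=C(C)[C@@H]1C[C@@]2(C=O)C(=O)[C@@]3(C/C=C(\C)CCC=C(C)C)C[C@@H](C[C@H]2C1(C)C)C(C)(C)C(C(=O)C(C)C)=C3O
F3 | step 19 | caged C2 carbinol (either C2 epimer) | C=C(C)[C@@H]1C[C@@]23C(=O)[C@@]4(C/C=C(\C)CCC=C(C)C)C[C@@H](C[C@H]2C1(C)C)C(C)(C)[C@](C(=O)C(C)C)(C4=O)C3O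
F4 | step 17 | 3a-tert-butyl 5-methyl 7-(2,5-dimethyl-4-oxohexan-2-yl)-1,1-dimethyl-4-oxo-2-(prop-1-en-2-yl)octahydroazulene-3a,5(1H)-dicarboxylate (C5 labile) | C=C(C)[C@@H]1C[C@@]2(C(=O)OC(C)(C)C)C(=O)C(C(=O)OC)C[C@@H](C[C@H]2C1(C)C)C(C)(C)CC(=O)C(C)C
F5 | step 14 | tert-butyl 1,1-dimethyl-6-(2-methylbut-3-en-2-yl)-4-oxo-2-(prop-1-en-2-yl)octahydro-3aH-indene-3a-carboxylate | C=C(C)[C@@H]1C[C@@]2(C(=O)OC(C)(C)C)C(=O)C[C@@H](C[C@H]2C1(C)C)C(C)(C)C=C
F6 | step 14 | tert-butyl 6-(4-hydroxy-2-methylbutan-2-yl)-1,1-dimethyl-4-oxo-2-(prop-1-en-2-yl)octahydro-3aH-indene-3a-carboxylate | C=C(C)[C@@H]1C[C@@]2(C(=O)OC(C)(C)C)C(=O)C[C@@H](C[C@H]2C1(C)C)C(C)(C)CCO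
F7 | step 14 | tert-butyl 1,1-dimethyl-6-(2-methyl-4-oxobutan-2-yl)-4-oxo-2-(prop-1-en-2-yl)octahydro-3aH-indene-3a-carboxylate | C=C(C)[C@@H]1C[C@@]2(C(=O)OC(C)(C)C)C(=O)C[C@@H](C[C@H]2C1(C)C)C(C)(C)CC=O
F8 | step 14 | tert-butyl 6-(4-hydroxy-2,5-dimethylhexan-2-yl)-1,1-dimethyl-4-oxo-2-(prop-1-en-2-yl)octahydro-3aH-indene-3a-carboxylate (either carbinol epimer) | C=C(C)[C@@H]1C[C@@]2(C(=O)OC(C)(C)C)C(=O)C[C@@H](C[C@H]2C1(C)C)C(C)(C)CC(O)C(C)C
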